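## Retrosynthetic overview

1. The target comes from its bis-silyl ether by fluoride removal of two aryl silyl groups.
2. Ring B is closed last by a biomimetic cationic cyclisation that forges the C1–C8 quaternary–quaternary bond in a fully substituted, dearomatised acylphloroglucinol (aroyl, geranyl and both prenyls already in place). This replaces the usual malonyl annulation of a cyclohexanone with late bridgehead and C3 chemistry.
3. Ring A is built before it by a de novo [3+3] union: γ-acylation of an aryl 1,3-diketone dianion, then Claisen closure onto a lactone carbonyl.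
4. Stereochemistry: a temporary δ-lactone made from (R)-lavandulol relays C7 to the C5 quaternary centre by anti C-acylation; C1 then follows from the bicyclic constraint.
5. Order of ring formation: δ-lactone (relay ring, opened again) → ring A (cyclohexanetrione) → ring B (cyclohexanone of the bicyclo[3.3.1]nonane).

Assumption: (R)-(−)-lavandulol of high ee and ethyl 5-methylhex-4-enoate are purchased; core atoms carry the final bicyclononane numbering (C1–C9) throughout; tautomeric di- and triketones are drawn as one enol form.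

## Route

Step 1
Reactants: 1 (R)-lavandulol
Product: 2 (R)-lavandulyl iodide
Conditions: PPh3, I2, imidazole, CH2Cl2, 0 °C → rt
Reagents that add atoms: iodine, [I][I]
Why: Appel-type iodination (SN2 at the primary carbinol carbon) leaves the adjacent stereocentre and both alkenes untouched.

Step 2
Reactants: 2 (R)-lavandulyl iodide; 3 dimethyl malonate
Product: 5 dimethyl 2-lavandulylmalonate, via sodium dimethyl malonate 4 (not isolated)
Conditions: NaH, 3 (2.5 equiv), THF/DMF, 0 °C; then 2, 60 °C
Reagents that add atoms: none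
Why: Malonic ester alkylation, in which the soft, weakly basic malonate anion displaces the β-branched iodide by SN2 where a simple ester enolate would risk E2 to a conjugated diene.

Step 3
Reactants: 5 dimethyl 2-lavandulylmalonate
Product: 7 (4R)-7-methyl-4-(prop-1-en-2-yl)oct-6-enoic acid, via lavandulylmalonic acid 6 (not isolated)
Conditions: KOH, MeOH/H2O, 60 °C; 1 M HCl, 0 °C; then pyridine, 100 °C
Reagents that add atoms: potassium hydroxide, [K+].[OH-]
Why: Saponification followed by thermal decarboxylation of the malonic acid (malonic ester synthesis), run in pyridine so that neither alkene sees acid.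

Step 4
Reactants: 7 (4R)-7-methyl-4-(prop-1-en-2-yl)oct-6-enoic acid
Product: 8 (5R)-6,6-dimethyl-5-prenyloxan-2-one
Conditions: Co(salen), Co(C16H14N2O2) (divalent cobalt, 5 mol %), N-fluoro-2,4,6-trimethylpyridinium triflate, (Me2SiH)2O, PhCF3, 0 °C → rt
Reagents that add atoms: none
Why: Mukaiyama-type hydrogen-atom-transfer/radical–polar crossover hydroacyloxylation, in which the cobalt hydride adds H fastest to the less hindered 1,1-disubstituted alkene and only that tertiary centre can be captured 6-exo by the carboxylate, so the prenyl alkene and the stereocentre survive.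

Step 5
Reactants: 8 (5R)-6,6-dimethyl-5-prenyloxan-2-one; 9 geranyl bromide
Product: 11 3-geranyl lactone (both C3 epimers), via lactone lithium enolate 10 (not isolated)
Conditions: LiN(iPr)2, THF, –78 °C; then 9, –78 → –30 °C
Reagents that add atoms: none
Why: Lactone enolate SN2 alkylation with the allylic bromide gives the linear (E)-geranyl product, and the new C3 centre is planarised again in step 6 so its configuration does not matter.

Step 6
Reactants: 11 3-geranyl lactone
Product: 13 phenyl 3-geranyl-2-oxo-5-prenyloxane-3-carboxylate (phenoxycarbonyl trans to prenyl), via geranyl lactone lithium enolate 12 (not isolated)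
Conditions: LiN(iPr)2, THF, –78 °C; then ClCO2Ph, –78 °C
Reagents that add atoms: phenyl chloroformate, O=C(Cl)Oc1ccccc1
Why: Chloroformate C-acylation of the tetrasubstituted lithium enolate (Claisen type), where the electrophile adds axially to the half-chair enolate on the face anti to the C5 prenyl group, setting the quaternary centre (future C5) with phenoxycarbonyl trans and geranyl cis to prenyl by 1,3-induction from the lavandulol stereocentre.

Step 7
Reactants: 14 3',4'-dihydroxyacetophenone
Product: 15 3',4'-bis(triisopropylsilyloxy)acetophenone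
Conditions: TIPSCl, imidazole, DMF, 40 °C
Reagents that add atoms: chlorotri(propan-2-yl)silane, CC(C)[Si](Cl)(C(C)C)C(C)C
Why: Phenol silylation; the bulky silyl ethers tolerate the amide bases and alkoxides of steps 8 and 9 and the formic acid of step 10, and leave with fluoride at the end.

Step 8
Reactants: 15 3',4'-bis(triisopropylsilyloxy)acetophenone; 16 ethyl 5-methylhex-4-enoate
Product: 18 1-[3,4-bis(triisopropylsilyloxy)phenyl]-7-methyloct-6-ene-1,3-dione, via ketone lithium enolate 17 (not isolated)
Conditions: LiN(SiMe3)2 (2.2 equiv), THF, –78 °C; then 16, –78 °C → rt; 1 M HCl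
Reagents that add atoms: none
Why: Crossed Claisen condensation of the preformed methyl ketone enolate with the ester, driven by deprotonation of the β-diketone product.

Step 9
Reactants: 13 phenyl 3-geranyl-2-oxo-5-prenyloxane-3-carboxylate; 18 1-[3,4-bis(triisopropylsilyloxy)phenyl]-7-methyloct-6-ene-1,3-dione
Product: 21 dearomatised acylphloroglucinol carbinol, via diketone dilithium dianion 19 (not isolated), via triketone lactone 20 (not isolated)
Conditions: 18 (2.2 equiv), LiN(iPr)2 (4.5 equiv), THF, –78 → 0 °C; then 13, –78 °C → rt; 1 M HCl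
Reagents that add atoms: none
Why: Hauser–Harris γ-acylation of the diketone dianion by the aryl ester (far more electrophilic than the hindered tert-alkyl lactone), then biomimetic Claisen (Dieckmann-type) closure of the central diketone carbon onto the lactone carbonyl builds ring A and frees the tertiary carbinol; no bond to a stereocentre is touched, and because the ester carbon becomes C9 and the lactone carbon C4 the quaternary centre has the configuration needed for the 7-endo series.

Step 10
Reactants: 21 dearomatised acylphloroglucinol carbinol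
Product: 22 bis(triisopropylsilyl) ether of the target
Conditions: HCO2H/CH2Cl2 (4:1), rt, stopped at full conversion
Reagents that add atoms: none
Why: Biomimetic cationic cyclisation (SN1 ionisation of the tertiary carbinol and C-alkylation of the enol at prenyl-bearing C1, the more nucleophilic carbon because C3 is deactivated by the aroyl group, while O-alkylated isomers are tert-alkyl vinylogous esters that re-ionise) forms the C1–C8 bond and ring B; C1 is fixed by the bridging geometry and C7 is carried over, giving the 7-endo prenyl.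

Step 11
Reactants: 22 bis(triisopropylsilyl) ether of the target
Product: 23 target CNP0160101.2
Conditions: TBAF, AcOH, THF, 0 °C
Reagents that add atoms: none
Why: Fluoride desilylation of the two aryl silyl ethers under buffered, non-acidic conditions that cannot cyclise the enol onto the prenyl or geranyl alkenes.

## Compound list

1 | (R)-lavandulol, (2R)-5-methyl-2-(prop-1-en-2-yl)hex-4-en-1-ol | OC[C@H](CC=C(C)C)C(C)=C | starting material
2 | (R)-lavandulyl iodide, (3R)-3-(iodomethyl)-2,6-dimethylhepta-1,5-diene | IC[C@H](CC=C(C)C)C(C)=C | intermediate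
3 | dimethyl malonate | COC(=O)CC(=O)OC | starting material
4 | sodium dimethyl malonate (sodium enolate of 3) | [Na+].COC(=O)[CH-]C(=O)OC | intermediate
5 | dimethyl 2-lavandulylmalonate, dimethyl 2-[5-methyl-2-(prop-1-en-2-yl)hex-4-en-1-yl]propanedioate, stereocentre unchanged from 1 | COC(=O)C(C[C@H](CC=C(C)C)C(C)=C)C(=O)OC | intermediate
6 | 2-lavandulylmalonic acid, stereocentre unchanged from 1 | OC(=O)C(C[C@H](CC=C(C)C)C(C)=C)C(=O)O | intermediate
7 | (4R)-7-methyl-4-(prop-1-en-2-yl)oct-6-enoic acid | OC(=O)CC[C@H](CC=C(C)C)C(C)=C | intermediate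
8 | (5R)-6,6-dimethyl-5-(3-methylbut-2-en-1-yl)oxan-2-one | O=C1CC[C@H](CC=C(C)C)C(C)(C)O1 | intermediate
9 | geranyl bromide, (2E)-1-bromo-3,7-dimethylocta-2,6-diene | CC(C)=CCC/C(C)=C/CBr | starting material
10 | lithium enolate of 8 | [Li+].[O-]C1=CC[C@H](CC=C(C)C)C(C)(C)O1 | intermediate
11 | 3-[(2E)-3,7-dimethylocta-2,6-dien-1-yl]-6,6-dimethyl-5-(3-methylbut-2-en-1-yl)oxan-2-one, C5 as in 8, both C3 epimers | O=C1C(C/C=C(\C)CCC=C(C)C)C[C@H](CC=C(C)C)C(C)(C)O1 | intermediate
12 | lithium enolate of 11 | [Li+].[O-]C1=C(C/C=C(\C)CCC=C(C)C)C[C@H](CC=C(C)C)C(C)(C)O1 | intermediate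
13 | phenyl (3S,5S)-3-[(2E)-3,7-dimethylocta-2,6-dien-1-yl]-6,6-dimethyl-5-(3-methylbut-2-en-1-yl)-2-oxooxane-3-carboxylate; phenoxycarbonyl trans and geranyl cis to the C5 prenyl | CC(C)=CCC/C(C)=C/C[C@]1(C(=O)Oc2ccccc2)C[C@H](CC=C(C)C)C(C)(C)OC1=O | intermediate
14 | 3',4'-dihydroxyacetophenone | CC(=O)c1ccc(O)c(O)c1 | starting material
15 | 3',4'-bis(triisopropylsilyloxy)acetophenone | CC(=O)c1ccc(O[Si](C(C)C)(C(C)C)C(C)C)c(O[Si](C(C)C)(C(C)C)C(C)C)c1 | intermediate
16 | ethyl 5-methylhex-4-enoate | CCOC(=O)CCC=C(C)C | starting material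
17 | lithium enolate of 15 | [Li+].C=C([O-])c1ccc(O[Si](C(C)C)(C(C)C)C(C)C)c(O[Si](C(C)C)(C(C)C)C(C)C)c1 | intermediate
18 | 1-[3,4-bis(triisopropylsilyloxy)phenyl]-7-methyloct-6-ene-1,3-dione | CC(C)=CCCC(=O)CC(=O)c1ccc(O[Si](C(C)C)(C(C)C)C(C)C)c(O[Si](C(C)C)(C(C)C)C(C)C)c1 | intermediate
19 | dilithium 1,3-dianion of 18 (γ-carbanion at C4 of the dione) | [Li+].[Li+].CC(C)=CCC=C([O-])C=C([O-])c1ccc(O[Si](C(C)C)(C(C)C)C(C)C)c(O[Si](C(C)C)(C(C)C)C(C)C)c1 | intermediate
20 | triketone lactone: 3-{5-[3,4-bis(triisopropylsilyloxy)phenyl]-2-(3-methylbut-2-en-1-yl)-3,5-dioxopentanoyl}-3-geranyl-6,6-dimethyl-5-prenyloxan-2-one, ring stereocentres as in 13 (present as its lithium enolate) | CC(C)=CCC/C(C)=C/C[C@]1(C(=O)C(CC=C(C)C)C(=O)CC(=O)c2ccc(O[Si](C(C)C)(C(C)C)C(C)C)c(O[Si](C(C)C)(C(C)C)C(C)C)c2)C[C@H](CC=C(C)C)C(C)(C)OC1=O | intermediate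
21 | 2-[3,4-bis(triisopropylsilyloxy)benzoyl]-6-[(2E)-3,7-dimethylocta-2,6-dien-1-yl]-3,5-dihydroxy-6-[2-(2-hydroxypropan-2-yl)-5-methylhex-4-en-1-yl]-4-(3-methylbut-2-en-1-yl)cyclohexa-2,4-dien-1-one; quaternary centre and side-chain stereocentre as set in 13 | CC(C)=CCC/C(C)=C/C[C@]1(C[C@H](CC=C(C)C)C(C)(C)O)C(=O)C(C(=O)c2ccc(O[Si](C(C)C)(C(C)C)C(C)C)c(O[Si](C(C)C)(C(C)C)C(C)C)c2)=C(O)C(CC=C(C)C)=C1O | intermediate
22 | (1S,5S,7S)-3-[3,4-bis(triisopropylsilyloxy)benzoyl]-5-[(2E)-3,7-dimethylocta-2,6-dien-1-yl]-4-hydroxy-8,8-dimethyl-1,7-bis(3-methylbut-2-en-1-yl)bicyclo[3.3.1]non-3-ene-2,9-dione (7-endo prenyl) | CC(C)=CCC/C(C)=C/C[C@]12C[C@H](CC=C(C)C)C(C)(C)[C@](CC=C(C)C)(C(=O)C(C(=O)c3ccc(O[Si](C(C)C)(C(C)C)C(C)C)c(O[Si](C(C)C)(C(C)C)C(C)C)c3)=C1O)C2=O | intermediate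
23 | CNP0160101.2, (1S,5S,7S)-3-(3,4-dihydroxybenzoyl)-5-[(2E)-3,7-dimethylocta-2,6-dien-1-yl]-4-hydroxy-8,8-dimethyl-1,7-bis(3-methylbut-2-en-1-yl)bicyclo[3.3.1]non-3-ene-2,9-dione (7-endo prenyl) | CC(C)=CCC/C(C)=C/C[C@]12C[C@H](CC=C(C)C)C(C)(C)[C@](CC=C(C)C)(C(=O)C(C(=O)c3ccc(O)c(O)c3)=C1O)C2=O | target

## Step count and risk

Total step count: 11. Longest linear sequence: 9 steps (steps 1–6, 9, 10, 11, from 1 to 23); the aryl branch (steps 7 and 8) joins at step 9.

The three steps most likely to fail:

Step 10 (cationic ring closure). Possible failures are O- instead of C-alkylation, attack at C3 instead of C1, hydride shift or elimination at the C8 cation eroding C7, and acid-induced cyclisation of the geranyl chain. The fallback sets out from 21 and comes back at 22, and replaces protic ionisation by an aprotic tert-alkylation of an O-blocked nucleophile. Trifluoroacetic anhydride and pyridine at 0 °C esterify the tertiary alcohol (enol esters are hydrolysed on bicarbonate work-up) to give the tertiary trifluoroacetate F4. TMSCl and Et3N then silylate both enols to give the bis(trimethylsilyl) dienol ether F5. Catalytic TMSOTf with 2,6-di-tert-butyl-4-methylpyridine in CH2Cl2 at –78 °C ionises the ester, and the silyl enol ether can only capture the cation at C1 (Reetz/Mukaiyama-type SN1 alkylation). Aqueous work-up removes the silyl groups and returns 22.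

Step 9 ([3+3] union). The secondary γ-carbanion may acylate the neopentyl-type ester slowly, and the Claisen closure onto the hindered lactone may stall. The fallback sets out from 13 and 15 and comes back at 21, and moves the C1 prenyl group to after ring formation. Ketone 15 is condensed with ethyl acetate (LiN(SiMe3)2, THF) to the aroylacetone F2. F2, used in place of 18 under the conditions of step 9, offers an unhindered primary γ-carbanion and gives the des-prenyl trione carbinol F3. C-prenylation of F3 at its only free ring CH (K2CO3, prenyl bromide, acetone, rt) then gives 21.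

Step 4 (chemoselective lactonisation). Hydrogen-atom transfer may not discriminate enough between the isopropenyl and prenyl alkenes. The fallback sets out from 7 and comes back at 8, and uses an ionic, reversible activation. Iodolactonisation (I2, NaHCO3, MeCN, 0 °C) traps only the isopropenyl iodonium ion 6-exo and gives the iodomethyl lactone F1. Reductive deiodination (n-Bu3SnH, catalytic (PhSe)2, AIBN, benzene, 80 °C; benzeneselenol-mediated hydrogen transfer outruns 5-exo closure of the primary radical onto the prenyl alkene) gives 8.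

## Further compounds

F1 | step 4 | 6-(iodomethyl)-6-methyl-5-(3-methylbut-2-en-1-yl)oxan-2-one, C5 as in 8, both C6 epimers | O=C1CC[C@H](CC=C(C)C)C(C)(CI)O1
F2 | step 9 | 1-[3,4-bis(triisopropylsilyloxy)phenyl]butane-1,3-dione | CC(=O)CC(=O)c1ccc(O[Si](C(C)C)(C(C)C)C(C)C)c(O[Si](C(C)C)(C(C)C)C(C)C)c1
F3 | step 9 | des-prenyl analogue of 21 (ring CH in place of the prenyl-bearing carbon), stereocentres as in 21 | CC(C)=CCC/C(C)=C/C[C@]1(C[C@H](CC=C(C)C)C(C)(C)O)C(=O)C(C(=O)c2ccc(O[Si](C(C)C)(C(C)C)C(C)C)c(O[Si](C(C)C)(C(C)C)C(C)C)c2)=C(O)C=C1O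
F4 | step 10 | tertiary trifluoroacetate of 21 | CC(C)=CCC/C(C)=C/C[C@]1(C[C@H](CC=C(C)C)C(C)(C)OC(=O)C(F)(F)F)C(=O)C(C(=O)c2ccc(O[Si](C(C)C)(C(C)C)C(C)C)c(O[Si](C(C)C)(C(C)C)C(C)C)c2)=C(O)C(CC=C(C)C)=C1O
F5 | step 10 | bis(trimethylsilyl) dienol ether of F4 | CC(C)=CCC/C(C)=C/C[C@]1(C[C@H](CC=C(C)C)C(C)(C)OC(=O)C(F)(F)F)C(=O)C(C(=O)c2ccc(O[Si](C(C)C)(C(C)C)C(C)C)c(O[Si](C(C)C)(C(C)C)C(C)C)c2)=C(O[Si](C)(C)C)C(CC=C(C)C)=C1O[Si](C)(C)C
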